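The readings are simulated for an exercise; noise was put on by code.

The readings cannot count chains: they give Z and J, and the same J can sit in few long chains or many short ones.

| flask | Z | X | D | L | remark | time |
|---|---|---|---|---|---|---|
| larch | 2 M (fed, over 50 min) | 0.060 M | 2 mol% | 13 mM | the very flask that is asked about, followed so far; the fed solution adds 0.10 times the starting volume |  |
| cedar | 2 M (fed, over 50 min) | 0.12 M | 2 mol% | 13 mM | run made earlier; the fed solution adds 0.10 times the starting volume |  |
| flask | 2.0 M (fed, over 50 min) | 0.0600 M | 2 mol% | 13 mM | the fed solution adds 0.10 times the starting volume | 50 h |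

| run | time / h | J / % | Z / % |
|---|---|---|---|
| larch | 0.333 | 0.2 | 36.7 |
| larch | 1.00 | 13.2 | 86.5 |
| larch | 2.00 | 26.9 | 72.1 |
| larch | 3.00 | 30.4 | 70.5 |
| larch | 4.00 | 33.3 | 65.4 |
| cedar | 1.50 | 12.2 | 87.5 |
| cedar | 3.00 | 17.3 | 82.5 |
| cedar | 6.00 | 17.1 | 82.9 |
| cedar | 10.0 | 17.8 | 82.5 |
| cedar | 20.0 | 18.5 | 83.8 |

(standard deviation of a reading: 1 percentage point)

- every charge counts on the volume at the start, and the solution that is fed holds the whole dose
- the average divides the monomer in chains by the number of chains begun, living and dead together
- what was read earlier has a scatter of 1 percentage point, one standard deviation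
- the earlier runs do not show the number of chains; that part of a forecast is a guess
- percentages count the whole charge, also what has not yet gone in

- whether the average number of monomer units in a chain (chains begun, living or dead) reaches 10 by 50 h (yes / no)
- average number of monomer units in a chain (chains begun, living or dead) at 50 h

The bench rule takes each D as one chain, so the length is the part of Z reacted times Z over D, here 50.0. On the larch reading of 33.3 % at 4.00 h it gives 16.6. The rule stops working where something else can take D, and in larch the charge of L over the charge of D is 0.325, a third. No run varies L, so its role is my guess: L removes D one for one before chains begin. I call what remains the live charge n, the D charged less the L charged: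

n = c(Z)·d − c(L) = 0.0270 M

DP = c(Z)·y / n

Here c(Z) and c(L) are the charges of Z and L, d is the loading of D, y is the part of Z in chains, and DP is the average number of units in a chain. With y at the last larch reading, I get DP = 24.7. Length 10 needs y = 13.5 %, and larch read more than that, 26.9 % at 2.00 h.

The forecast said yes and 17.5, with the remark “This chain count is a guess”; my reckoning, on the reading at 4.00 h, already stands higher.

The flask gave yes and 29.4.

    Z + D → Q + J (k = 0.00260 /M/s)
    Z + Q → J + Q, rate k2*[Q]*[Z] (k = 0.00370 /M/s)
    Q + X → E (k = 0.00400 /M/s)
    D + L → G (k = 0.450 /M/s)

At 50.0 h the flask held J 39.7 %, which over n gives DP = 29.4. L, the limiting reagent of D + L, stood at 0 %. At 1.55 h in the flask, Q had a half-life of 1.2 h by Q + X to E, shorter than the 5.0 h of Z by Z to J. At 50.0 h the flask held Q at 6.29 × 10⁻¹² M and Z at 60.3 %.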